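**Remark on the chemistry (numbering and configuration):** daucane numbering is used: C1 = quaternary ring-fusion carbon with CH3, C2 and C3 = CH2, C4 = CH–iPr, C5 = ring-fusion C–OH, C6 = CH2, C7 = CH–O-acyl, C8 = olefinic C–CH3, C9 = olefinic CH, C10 = CH2. The SMILES is read as 1R,4R,5S,7R, which is (3R,3aS,5R,8aR) in azulene numbering. CH3 (C1), OH (C5) and iPr (C4) lie on one face of the cyclopentane (called β here); C6 and C10 are α (cis ring fusion); the C7 oxygen is α, anti to C5–OH.

## The problem

1. The skeleton is a cis-fused bicyclo[5.3.0]decene: cyclopentane ring A (C1–C5) and cycloheptene ring B (C5–C6–C7–C8–C9–C10–C1) share the C1–C5 bond, which joins an all-carbon quaternary centre to a tertiary carbinol carbon.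
2. Ring A carries three contiguous stereocentres (C4, C5, C1) with iPr, OH and CH3 all β. Both ring-B bonds to ring A (C1–C10 and C5–C6) therefore have to be made anti to the isopropyl group, while the C5 oxygen must end syn to it.
3. C4 cannot be set late in the required sense. Its only functionalised neighbour is C5, and hydrogen delivered to a C4 olefin from the C5–OH or from the convex face of the bicycle would put iPr anti to OH. C4 is therefore the centre to buy; C1 and C5 are relayed from it across ring A, and C7 is relayed from C5–OH across C6 (1,3-anti).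
4. The feature that makes the key step possible: the only heteroatom of ring A sits on C5, between the methyl-bearing C1 and the isopropyl-bearing C4. Ring A is thus a masked 2,2,5-trisubstituted cyclopentanone whose enolate towards C1 and whose carbonyl C5 are both shielded on the β face by the C4 isopropyl group. The same ring (CH3 on C1, O on C5, iPr on C4) is also the six-membered ring of limonene with one ring carbon cut out.
5. Ring B needs a seven-membered closure that includes a cis trisubstituted olefin (CH3 on C8) next to the oxygenated C7.
6. Sensitive points are: the tertiary β-hydroxy carbonyl stage (retro-aldol, dehydration); C4, which can epimerise whenever C5 is a ketone; the 6-hydroxy-cycloheptenone stage, where C5–OH can add across ring B to C9 (transannular oxa-Michael); and the allylic ester, which ionises under acid.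

## Retrosynthesis

**C7–O acyl bond.** Target 21 is cut to diol 19 and acid chloride 20. The tertiary C5–OH is neopentyl-like and flanked by two fully substituted neighbours, so only the secondary allylic C7–OH should be acylated and no protecting group is needed. The precursor loses the whole aryl ester.

**C7–H bond.** Diol 19 comes from hydroxy enone 18. The C7 stereocentre is the only one with no neighbour in ring A; setting it by hydride delivery from the C5 hydroxyl gives the anti-1,3 relation by an internal mechanism. The alternative, an undirected attack on a flexible seven-membered ring, would leave the facial outcome open. The forward reaction must reduce the carbonyl in 1,2 fashion and faster than C5–OH adds to C9.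

**C7–C8 bond (ring B closure).** Enone 18 is opened to the iodo-alkenyl Weinreb amide 15 (through alkenyllithium 16 and tetrahedral adduct 17). Cutting at C8=C9 would need an olefin-forming ring closure on a hindered 1,1-disubstituted olefin. Cutting at C5–C6 would close the ring by a reversible seven-membered aldol. At C7–C8 the closure is an irreversible acylation, and the cis olefin with its methyl is already in the chain, so no geometry is decided in the ring-forming step. The precursor is monocyclic.

**C5–C6 bond.** Amide 15 comes from ketone 12 and acetamide 13 (as enolate 14). The two-carbon unit C6–C7 enters at the acid oxidation level that the next step needs. The forward addition must occur on the α face of C5, anti to the C4 isopropyl group, so that the oxygen ends β.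

**C1–C10 bond (key disconnection).** Ketone 12 is cut to the regiodefined lithium enolate 11 and allylic bromide 10. This cut removes the quaternary stereocentre and four of the five ring-B carbons not shared with ring A (C10, C9, C8 with its methyl) at once, leaving a ring with a single stereocentre. Enolate 11 must be formed without ever equilibrating towards C4, and is therefore taken from enol formate 6 rather than from the free ketone.

**Ring A from limonene.** Enol formate 6 comes from enal 5 by excision of the formyl carbon (Baeyer–Villiger: the C5–CHO bond is cut and oxygen is left on C5, with the double bond fixed towards C1). Enal 5 comes from keto aldehyde 4 by aldol ring contraction, 4 from p-menthene 2 by ozonolysis (through ozonide 3), and 2 from (S)-limonene 1 by selective hydrogenation. The stereocentre of 1 is kept as C4. It is never α to a carbonyl before C1 is quaternary.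

**Side chain.** Bromide 10 comes from (Z)-iodo alcohol 9, made from but-2-yn-1-ol 7 through the cyclic alkenylalanate 8, which fixes iodine cis to the CH2 group.

## Roads not taken

**Alternative 1:** (the most obvious) cut the C8=C9 double bond by ring-closing metathesis. Enolate 11 would be allylated to (2R,5R)-2-methyl-5-(propan-2-yl)-2-(prop-2-en-1-yl)cyclopentan-1-one A1; aldol addition of a C6–C7(=O)–C8(CH3)=CH2 unit to C5 would give the diene 1-[(1S,2R,5R)-1-hydroxy-2-methyl-5-(propan-2-yl)-2-(prop-2-en-1-yl)cyclopentyl]-3-methylbut-3-en-2-one A2; a ruthenium carbene (second-generation Hoveyda–Grubbs catalyst) would close ring B to 18. The step count is the same as in the chosen plan, so the choice rests on mechanism: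
- The aldol partner is a polymerisable Michael acceptor whose ketone enolate must add reversibly to a hindered, enolisable ketone; amide enolate 14 is not an acceptor and its adduct does not revert.
- The metathesis must join an electron-poor 1,1-disubstituted olefin to an allyl group on a neopentyl carbon to make a trisubstituted ring olefin, the slowest class of ring closure for these catalysts.
- In the chosen plan the olefin, its methyl and its geometry are bought with the alkylating agent, and the ring is closed by a fast, irreversible C–C acylation.

**Alternative 2:** cut C5–C6 by a desymmetrising intramolecular aldol. The triketone 2-methyl-2-(3-oxobutyl)cyclopentane-1,3-dione A3 (from 2-methylcyclopentane-1,3-dione and methyl vinyl ketone) would cyclise under D-proline catalysis (Hajos–Parrish reaction) to the cis-fused ketol (3aR,7aR)-3a-hydroxy-7a-methylhexahydro-1H-indene-1,5(4H)-dione A4. This sets C1 and C5 in one catalytic event, which is attractive. But A4 has ring B one carbon short (C8 with its methyl must be inserted regioselectively between C7 and C9), carries a C2 ketone that the target lacks, and lacks the C4 isopropyl group. That group would have to be added by conjugate addition to a C3=C4 enone on the face syn to the angular oxygen, against the usual anti preference of a γ-oxygen. The one centre that cannot be corrected by relay would be set last and against the substrate, and the sequence would be about twice as long.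

**Alternative 3:** cut C4–C5 and build ring A last by an intramolecular carbonyl-ene reaction. In the cycloheptenone (2R,6R)-6-[(tert-butyldimethylsilyl)oxy]-2,5-dimethyl-2-(4-methylpent-3-en-1-yl)cyclohept-4-en-1-one A5 the C5 carbonyl would take an allylic hydrogen from the prenyl-type terminus while C4 bonds to C5. The six-membered transition state places OH cis to the angular methyl and cis to the new isopropenyl group, giving (3R,3aS,5R,8aR)-5-[(tert-butyldimethylsilyl)oxy]-6,8a-dimethyl-3-(prop-1-en-2-yl)-2,3,4,5,8,8a-hexahydroazulen-3a(1H)-ol A6, so C5 and C4 would be set from C1 in one event. The difficulty is moved into A5: an all-carbon quaternary stereocentre on a seven-membered ring, a remote C7 stereocentre that nothing controls, the C8 methyl and the C8=C9 olefin would each need their own steps (for example an enantioselective palladium-catalysed allylic alkylation, then chain extension). That run-up is longer than the whole chosen route. The ene step would also need Lewis-acid activation of a hindered ketone next to an ionisable allylic silyl ether, and the final hydrogenation would have to tell isopropenyl from C8=C9.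

Key step: step 7

## Route

Step 1
Reactants: 1 (S)-(−)-limonene [(4S)-1-methyl-4-(prop-1-en-2-yl)cyclohex-1-ene]
Product: 2 (4S)-1-methyl-4-(propan-2-yl)cyclohex-1-ene
Conditions: H2 (1 atm), RhCl(PPh3)3 (cat.), benzene–EtOH, rt
Reagents that add atoms: none
Why: Homogeneous hydrogenation with RhCl(PPh3)3 reduces the 1,1-disubstituted isopropenyl olefin much faster than the trisubstituted ring olefin; the stereocentre (the future C4) is not touched.

Step 2
Reactants: 2 (4S)-1-methyl-4-(propan-2-yl)cyclohex-1-ene
Product: 4 (3S)-6-oxo-3-(propan-2-yl)heptanal, via ozonide 3 (not isolated)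
Conditions: O3, CH2Cl2, −78 °C; then PPh3, −78 °C to rt
Reagents that add atoms: ozone, [O-][O+]=O
Why: Ozonolysis of the only olefin with reductive work-up cuts the C1=C2 bond of the p-menthane ring; the stereocentre is β to the aldehyde and δ to the ketone, so it cannot epimerise.

Step 3
Reactants: 4 (3S)-6-oxo-3-(propan-2-yl)heptanal
Product: 5 (5R)-2-methyl-5-(propan-2-yl)cyclopent-1-ene-1-carbaldehyde
Conditions: piperidine, AcOH, benzene, reflux (removal of water)
Reagents that add atoms: none
Why: Intramolecular aldol condensation: the piperidine enamine of the aldehyde attacks the methyl ketone (five-membered ring) and water is lost to give the conjugated enal, a ring contraction of the terpene ring. C4 is attached to the α-carbon of the enal and is not acidified, so its configuration should hold (the CIP descriptor changes only because the priorities change).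

Step 4
Reactants: 5 (5R)-2-methyl-5-(propan-2-yl)cyclopent-1-ene-1-carbaldehyde
Product: 6 (5R)-2-methyl-5-(propan-2-yl)cyclopent-1-en-1-yl formate
Conditions: 30% aq. H2O2, bis(2-nitrophenyl) diselenide (cat.), CH2Cl2, rt
Reagents that add atoms: hydrogen peroxide, OO
Why: Baeyer–Villiger oxidation of an α,β-unsaturated aldehyde by the areneseleninic peracid formed in the flask: the alkenyl carbon migrates to oxygen and an enol formate results. The superfluous ring carbon of limonene leaves as formate, oxygen is placed on C5, and the enol double bond is fixed towards C1.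

Step 5
Reactants: 7 but-2-yn-1-ol
Product: 9 (2Z)-3-iodobut-2-en-1-ol, via alkenylalanate 8 (not isolated)
Conditions: NaAlH2(OCH2CH2OMe)2, THF, 0 °C to rt; then I2, −78 to 0 °C
Reagents that add atoms: iodine, II
Why: Hydroxyl-directed trans-hydroalumination gives the five-membered alkenylalanate 8, and iodinolysis of the C–Al bond with retention puts iodine on C3 cis to the CH2O group.

Step 6
Reactants: 9 (2Z)-3-iodobut-2-en-1-ol
Product: 10 (2Z)-1-bromo-3-iodobut-2-ene
Conditions: PPh3, CBr4, CH2Cl2, 0 °C
Reagents that add atoms: tetrabromomethane, BrC(Br)(Br)Br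
Why: Appel reaction of a primary allylic alcohol; SN2 displacement on the alkoxyphosphonium ion leaves the olefin geometry and the vinyl iodide untouched.

Step 7
Reactants: 6 (5R)-2-methyl-5-(propan-2-yl)cyclopent-1-en-1-yl formate; 10 (2Z)-1-bromo-3-iodobut-2-ene
Product: 12 (2R,5R)-2-[(2Z)-3-iodobut-2-en-1-yl]-2-methyl-5-(propan-2-yl)cyclopentan-1-one, via lithium enolate 11 (not isolated)
Conditions: MeLi (2 equiv), THF, 0 °C; then DMPU, 10, −78 to −20 °C
Reagents that add atoms: none
Why: Two equivalents of MeLi remove the formyl group of 6 (addition to the formate C=O, collapse to the enolate and acetaldehyde, which the second equivalent traps as lithium isopropoxide), so lithium enolate 11 forms with its double bond fixed between C5 and C1 and with no proton source that could move it towards C4. C-Alkylation by the primary allylic bromide 10 (SN2) then makes the C1–C10 bond and the quaternary stereocentre C1. The closest known reaction type is the regiospecific release of a lithium enolate from an enol ester with MeLi followed by alkylation to an α-quaternary ketone. No ring is closed; the step delivers C10, C9, C8 and the C8 methyl of ring B with the olefin already cis and with the iodine that will become the C7–C8 bond. C1 is controlled by C4: to avoid A(1,2) strain with the enolate oxygen the isopropyl group should sit pseudo-axial over the β face, so the electrophile should enter on the α face, giving C10 α and CH3 β as in the target. The step needs C- over O-alkylation (lithium counter-ion, soft allylic bromide), SN2 over SN2' (primary carbon, hindered iodo-olefin terminus), no enolate equilibration (aprotic medium, reactive electrophile at low temperature, so C4 keeps its configuration) and an intact vinyl iodide (enolates do not exchange with C–I bonds).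

Step 8
Reactants: 12 (2R,5R)-2-[(2Z)-3-iodobut-2-en-1-yl]-2-methyl-5-(propan-2-yl)cyclopentan-1-one; 13 N-methoxy-N-methylacetamide
Product: 15 2-[(1S,2R,5R)-1-hydroxy-2-[(2Z)-3-iodobut-2-en-1-yl]-2-methyl-5-(propan-2-yl)cyclopentyl]-N-methoxy-N-methylacetamide, via amide lithium enolate 14 (not isolated)
Conditions: 13, LiN(i-Pr)2, THF, −78 °C; then 12, −78 to −40 °C
Reagents that add atoms: none
Why: Aldol-type addition of an amide enolate to the ketone makes the C5–C6 bond; the nucleophile should attack the α face of C5, anti to the C4 isopropyl group (H on the α side of C4, iPr and CH3 on the β side), so the hydroxyl ends β, cis to CH3 and iPr. The tertiary aldolate of an amide does not revert at low temperature, and the Weinreb amide carries C7 at the oxidation level needed for ring closure.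

Step 9
Reactants: 15 2-[(1S,2R,5R)-1-hydroxy-2-[(2Z)-3-iodobut-2-en-1-yl]-2-methyl-5-(propan-2-yl)cyclopentyl]-N-methoxy-N-methylacetamide
Product: 18 (3R,3aS,8aR)-3a-hydroxy-6,8a-dimethyl-3-(propan-2-yl)-2,3,3a,4,8,8a-hexahydroazulen-5(1H)-one, via alkenyllithium alkoxide 16 (not isolated), via tetrahedral dilithium adduct 17 (not isolated)
Conditions: t-BuLi (3 equiv), Et2O–THF, −78 °C; then AcOH in THF, −78 °C
Reagents that add atoms: none
Why: After deprotonation of the hydroxyl, iodine–lithium exchange with retention gives alkenyllithium 16, which acylates itself on the Weinreb amide (Parham-type cyclisation, 7-exo-trig) and closes ring B at C7–C8. The chelated adduct 17 prevents a second addition and keeps the enone masked until the cold acidic quench, so alkoxide and enone never coexist.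

Step 10
Reactants: 18 (3R,3aS,8aR)-3a-hydroxy-6,8a-dimethyl-3-(propan-2-yl)-2,3,3a,4,8,8a-hexahydroazulen-5(1H)-one
Product: 19 (3R,3aS,5R,8aR)-6,8a-dimethyl-3-(propan-2-yl)-2,3,4,5,8,8a-hexahydroazulene-3a,5(1H)-diol
Conditions: Me4NBH(OAc)3, MeCN–AcOH, −30 °C
Reagents that add atoms: none
Why: Evans–Saksena reduction: the C5 hydroxyl exchanges onto boron and delivers hydride to the β face of the C7 carbonyl through a six-membered transition state, so the new C7–OH ends α, anti to C5–OH. The reagent does not reduce the enone in conjugate fashion or without the directing group.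

Step 11
Reactants: 19 (3R,3aS,5R,8aR)-6,8a-dimethyl-3-(propan-2-yl)-2,3,4,5,8,8a-hexahydroazulene-3a,5(1H)-diol; 20 3,4-dimethoxybenzoyl chloride
Product: 21 (3R,3aS,5R,8aR)-3a-hydroxy-6,8a-dimethyl-3-(propan-2-yl)-1,2,3,3a,4,5,8,8a-octahydroazulen-5-yl 3,4-dimethoxybenzoate
Conditions: 20, Et3N, DMAP (cat.), CH2Cl2, 0 °C
Reagents that add atoms: none
Why: DMAP-catalysed acylation; only the secondary allylic C7–OH should react, since the tertiary C5–OH lies between a quaternary carbon and an isopropyl-bearing carbon. The basic, non-ionising conditions leave the allylic C–O bond intact.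

## Compound list

1 | (S)-(−)-limonene, (4S)-1-methyl-4-(prop-1-en-2-yl)cyclohex-1-ene | CC1=CC[C@H](CC1)C(C)=C | starting material
2 | (4S)-1-methyl-4-(propan-2-yl)cyclohex-1-ene | CC1=CC[C@H](CC1)C(C)C | intermediate
3 | 1-methyl-4-(propan-2-yl)-7,8,9-trioxabicyclo[4.2.1]nonane (secondary ozonide of 2; isopropyl-bearing carbon as in 2, both orientations of the trioxolane bridge) | CC12CC[C@H](C(C)C)CC(O1)OO2 | intermediate
4 | (3S)-6-oxo-3-(propan-2-yl)heptanal | O=CC[C@H](CCC(C)=O)C(C)C | intermediate
5 | (5R)-2-methyl-5-(propan-2-yl)cyclopent-1-ene-1-carbaldehyde | O=CC1=C(C)CC[C@@H]1C(C)C | intermediate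
6 | (5R)-2-methyl-5-(propan-2-yl)cyclopent-1-en-1-yl formate | O=COC1=C(C)CC[C@@H]1C(C)C | intermediate
7 | but-2-yn-1-ol | CC#CCO | starting material
8 | sodium 2,2-bis(2-methoxyethoxy)-3-methyl-2,5-dihydro-1,2-oxaaluminol-2-uide (cyclic alkenylalanate) | CC1=CCO[Al-]1(OCCOC)OCCOC.[Na+] | intermediate
9 | (2Z)-3-iodobut-2-en-1-ol | OC/C=C(/C)I | intermediate
10 | (2Z)-1-bromo-3-iodobut-2-ene | BrC/C=C(/C)I | intermediate
11 | lithium (5R)-2-methyl-5-(propan-2-yl)cyclopent-1-en-1-olate | [Li+].[O-]C1=C(C)CC[C@@H]1C(C)C | intermediate
12 | (2R,5R)-2-[(2Z)-3-iodobut-2-en-1-yl]-2-methyl-5-(propan-2-yl)cyclopentan-1-one | O=C1[C@@H](C(C)C)CC[C@]1(C)C/C=C(/C)I | intermediate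
13 | N-methoxy-N-methylacetamide | CC(=O)N(C)OC | starting material
14 | lithium 1-[methoxy(methyl)amino]ethen-1-olate | [Li+].[O-]C(=C)N(C)OC | intermediate
15 | 2-[(1S,2R,5R)-1-hydroxy-2-[(2Z)-3-iodobut-2-en-1-yl]-2-methyl-5-(propan-2-yl)cyclopentyl]-N-methoxy-N-methylacetamide | CON(C)C(=O)C[C@]1(O)[C@@H](C(C)C)CC[C@]1(C)C/C=C(/C)I | intermediate
16 | lithium alkoxide of 15 with iodine replaced by lithium (olefin geometry retained; formally a (2E)-3-lithiobut-2-en-1-yl group because Li ranks below CH3) | CON(C)C(=O)C[C@]1(O[Li])[C@@H](C(C)C)CC[C@]1(C)C/C=C(/C)[Li] | intermediate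
17 | dilithium salt of the bicyclic N-methoxy-N-methyl hemiaminal at C7 (tetrahedral adduct, either configuration at C7) | CON(C)C1(O[Li])C[C@]2(O[Li])[C@@H](C(C)C)CC[C@]2(C)CC=C1C | intermediate
18 | (3R,3aS,8aR)-3a-hydroxy-6,8a-dimethyl-3-(propan-2-yl)-2,3,3a,4,8,8a-hexahydroazulen-5(1H)-one | O=C1C[C@]2(O)[C@@H](C(C)C)CC[C@]2(C)CC=C1C | intermediate
19 | (3R,3aS,5R,8aR)-6,8a-dimethyl-3-(propan-2-yl)-2,3,4,5,8,8a-hexahydroazulene-3a,5(1H)-diol | O[C@@H]1C[C@]2(O)[C@@H](C(C)C)CC[C@]2(C)CC=C1C | intermediate
20 | 3,4-dimethoxybenzoyl chloride | COc1ccc(C(=O)Cl)cc1OC | starting material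
21 | (3R,3aS,5R,8aR)-3a-hydroxy-6,8a-dimethyl-3-(propan-2-yl)-1,2,3,3a,4,5,8,8a-octahydroazulen-5-yl 3,4-dimethoxybenzoate (CNP0196585.1) | COc1ccc(C(=O)O[C@@H]2C[C@]3(O)[C@@H](C(C)C)CC[C@]3(C)CC=C2C)cc1OC | target

## Step count and risk

Total step count: 11. Longest linear sequence: 9 (steps 1, 2, 3, 4, 7, 8, 9, 10, 11); steps 5 and 6 make the alkylating agent.

**Step 7 (key step).** The isopropyl group that controls the new centre is 1,3 to the reacting carbon, so facial selectivity may be poor. Proton transfer between the product ketone and the enolate could also epimerise C4 or lead to a second alkylation. The fallback transfers chirality by a sigmatropic rearrangement instead of an enolate alkylation; it sets out from 5 and comes back at 12.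
- Luche reduction of 5 (NaBH4, CeCl3·7H2O) would give [(5R)-2-methyl-5-(propan-2-yl)cyclopent-1-en-1-yl]methanol F1.
- Johnson–Claisen rearrangement (triethyl orthoacetate, cat. propionic acid, 140 °C) would deliver the two-carbon chain to C1 within the allyl system, on the face away from the isopropyl group, giving ethyl 2-[(1R,3R)-1-methyl-2-methylidene-3-(propan-2-yl)cyclopentyl]acetate F2.
- i-Bu2AlH at −78 °C would give 2-[(1R,3R)-1-methyl-2-methylidene-3-(propan-2-yl)cyclopentyl]acetaldehyde F3.
- Stork–Zhao olefination ([Ph3PCH(I)CH3]I, NaN(SiMe3)2) would give (1R,3R)-1-[(2Z)-3-iodobut-2-en-1-yl]-1-methyl-2-methylidene-3-(propan-2-yl)cyclopentane F4.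
- Lemieux–Johnson cleavage (OsO4 cat., NaIO4) of the electron-rich exocyclic methylene would give 12.

**Step 4.** The electron-rich enol formate may be epoxidised by the peracid, or hydrolysed to the free ketone, which would lose the fixed position of the enol double bond. The fallback sets out from 5 and comes back at 11, which is alkylated as in step 7 to 12. Silylation of 5 (TBSOTf, Et3N) would give the dienol ether tert-butyldimethyl{[(5R)-2-methyl-5-(propan-2-yl)cyclopent-2-en-1-ylidene]methoxy}silane F5. Ozonolysis of its enol-ether double bond (one equivalent of O3, then Me2S) would give (5R)-2-methyl-5-(propan-2-yl)cyclopent-2-en-1-one F6. Conjugate reduction with LiBH(s-Bu)3 would then release enolate 11 regiospecifically.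

**Step 8.** The basic amide enolate may deprotonate the hindered ketone at C4 instead of adding, which returns starting material and can epimerise C4, or it may attack partly from the β face. The fallback sets out from 12 and comes back at 15. A Reformatsky reaction (Zn, ethyl bromoacetate, THF) uses a non-basic zinc enolate and would give ethyl 2-[(1S,2R,5R)-1-hydroxy-2-[(2Z)-3-iodobut-2-en-1-yl]-2-methyl-5-(propan-2-yl)cyclopentyl]acetate F7, which AlMe3 and N,O-dimethylhydroxylamine hydrochloride would convert into 15.

**Step 9.** The alkenyllithium may be quenched by internal proton transfer from C6–H before it reaches the amide. On work-up the C5 hydroxyl may add across the ring to C9 of the new enone (transannular oxa-Michael). The fallback closes the ring with a chromium reagent at the aldehyde level, without strong base; it sets out from 15 and comes back at 18. Reduction of 15 with i-Bu2AlH at −78 °C would give 2-[(1S,2R,5R)-1-hydroxy-2-[(2Z)-3-iodobut-2-en-1-yl]-2-methyl-5-(propan-2-yl)cyclopentyl]acetaldehyde F8. Nozaki–Hiyama–Kishi cyclisation (CrCl2, NiCl2 cat., DMSO) would give the allylic alcohol (3R,3aS,8aR)-6,8a-dimethyl-3-(propan-2-yl)-2,3,4,5,8,8a-hexahydroazulene-3a,5(1H)-diol as a mixture of C5 epimers F9, and MnO2 would oxidise the allylic hydroxyl to 18 under neutral conditions.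

**Step 10.** Exchange of the tertiary hydroxyl onto boron may be slow. Undirected reduction would then give the wrong C7 epimer, or acid-promoted oxa-Michael closure of 18 would compete. The fallback sets out from 18 and comes back at 21. A fast Luche reduction (NaBH4, CeCl3·7H2O, MeOH, −78 °C) is used, and whichever epimer forms is carried on: any 19 goes through step 11, while the epimer (3R,3aS,5S,8aR)-6,8a-dimethyl-3-(propan-2-yl)-2,3,4,5,8,8a-hexahydroazulene-3a,5(1H)-diol F10 would be esterified with inversion at C7 under Mitsunobu conditions (3,4-dimethoxybenzoic acid, PPh3, diisopropyl azodicarboxylate) to give 21.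

## Further compounds

F1 | step 7 | [(5R)-2-methyl-5-(propan-2-yl)cyclopent-1-en-1-yl]methanol | OCC1=C(C)CC[C@@H]1C(C)C
F2 | step 7 | ethyl 2-[(1R,3R)-1-methyl-2-methylidene-3-(propan-2-yl)cyclopentyl]acetate | CCOC(=O)C[C@@]1(C)CC[C@H](C(C)C)C1=C
F3 | step 7 | 2-[(1R,3R)-1-methyl-2-methylidene-3-(propan-2-yl)cyclopentyl]acetaldehyde | O=CC[C@@]1(C)CC[C@H](C(C)C)C1=C
F4 | step 7 | (1R,3R)-1-[(2Z)-3-iodobut-2-en-1-yl]-1-methyl-2-methylidene-3-(propan-2-yl)cyclopentane | C=C1[C@@H](C(C)C)CC[C@]1(C)C/C=C(/C)I
F5 | step 4 | tert-butyldimethyl{[(5R)-2-methyl-5-(propan-2-yl)cyclopent-2-en-1-ylidene]methoxy}silane | CC(C)(C)[Si](C)(C)OC=C1C(C)=CC[C@@H]1C(C)C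
F6 | step 4 | (5R)-2-methyl-5-(propan-2-yl)cyclopent-2-en-1-one | O=C1C(C)=CC[C@@H]1C(C)C
F7 | step 8 | ethyl 2-[(1S,2R,5R)-1-hydroxy-2-[(2Z)-3-iodobut-2-en-1-yl]-2-methyl-5-(propan-2-yl)cyclopentyl]acetate | CCOC(=O)C[C@]1(O)[C@@H](C(C)C)CC[C@]1(C)C/C=C(/C)I
F8 | step 9 | 2-[(1S,2R,5R)-1-hydroxy-2-[(2Z)-3-iodobut-2-en-1-yl]-2-methyl-5-(propan-2-yl)cyclopentyl]acetaldehyde | O=CC[C@]1(O)[C@@H](C(C)C)CC[C@]1(C)C/C=C(/C)I
F9 | step 9 | (3R,3aS,8aR)-6,8a-dimethyl-3-(propan-2-yl)-2,3,4,5,8,8a-hexahydroazulene-3a,5(1H)-diol, mixture of C5 epimers | OC1C[C@]2(O)[C@@H](C(C)C)CC[C@]2(C)CC=C1C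
F10 | step 10 | (3R,3aS,5S,8aR)-6,8a-dimethyl-3-(propan-2-yl)-2,3,4,5,8,8a-hexahydroazulene-3a,5(1H)-diol | O[C@H]1C[C@]2(O)[C@@H](C(C)C)CC[C@]2(C)CC=C1C
A1 | alternative 1 | (2R,5R)-2-methyl-5-(propan-2-yl)-2-(prop-2-en-1-yl)cyclopentan-1-one | O=C1[C@@H](C(C)C)CC[C@]1(C)CC=C
A2 | alternative 1 | 1-[(1S,2R,5R)-1-hydroxy-2-methyl-5-(propan-2-yl)-2-(prop-2-en-1-yl)cyclopentyl]-3-methylbut-3-en-2-one | C=C(C)C(=O)C[C@]1(O)[C@@H](C(C)C)CC[C@]1(C)CC=C
A3 | alternative 2 | 2-methyl-2-(3-oxobutyl)cyclopentane-1,3-dione | CC(=O)CCC1(C)C(=O)CCC1=O
A4 | alternative 2 | (3aR,7aR)-3a-hydroxy-7a-methylhexahydro-1H-indene-1,5(4H)-dione | O=C1C[C@]2(O)CCC(=O)[C@]2(C)CC1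
A5 | alternative 3 | (2R,6R)-6-[(tert-butyldimethylsilyl)oxy]-2,5-dimethyl-2-(4-methylpent-3-en-1-yl)cyclohept-4-en-1-one | O=C1C[C@@H](O[Si](C)(C)C(C)(C)C)C(C)=CC[C@@]1(C)CCC=C(C)C
A6 | alternative 3 | (3R,3aS,5R,8aR)-5-[(tert-butyldimethylsilyl)oxy]-6,8a-dimethyl-3-(prop-1-en-2-yl)-2,3,4,5,8,8a-hexahydroazulen-3a(1H)-ol | CC(C)(C)[Si](C)(C)O[C@@H]1C[C@]2(O)[C@@H](C(C)=C)CC[C@]2(C)CC=C1C
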